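**Retrosynthetic overview**
1. The C-7 hydroxyl goes in last, by SeO2 allylic hydroxylation of 14-deoxyandrographolide; the butenolide comes from a side-chain alkyne (hydroxymethylation, trans-hydroalumination/iodination, carbonylative lactonisation).
2. The 3,19-diol comes from a bicyclic C-3 ketone / C-19 ester by LiAlH4, which also releases the chiral auxiliary.
3. Key disconnection: C4–C5 and C9–C10, formed in one oxidative free-radical bicyclisation (Mn(OAc)3/Cu(OAc)2) of an acyclic (E,E)-dienyl α-methyl β-keto ester. Ring A closes first, then ring B, ending in the exocyclic alkene; a (+)-8-phenylmenthyl ester fixes the absolute sense.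
4. The keto ester comes from a methyl dienynoate and the auxiliary propanoate (crossed Claisen); the dienynoate from pent-4-ynal by two isopropenyl-Grignard / Johnson–Claisen cycles.

Assumption: (+)-8-phenylmenthol is a purchased, recoverable chiral auxiliary and is treated as a reagent; paraformaldehyde is written as monomeric formaldehyde.

Labdane numbering is used for the bicyclic compounds.

**Step 1**
Reactants: 1 pent-4-ynal; 2 isopropenylmagnesium bromide
Product: 3 rac-2-methylhept-1-en-6-yn-3-ol
Conditions: THF, −78 → 0 °C; then H2O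
Reagents that add atoms: none
Why: Grignard 1,2-addition to the aldehyde is far faster at −78 °C than deprotonation of the terminal alkyne; the carbinol centre is racemic and is destroyed in step 2.

**Step 2**
Reactants: 3 rac-2-methylhept-1-en-6-yn-3-ol; 4 trimethyl orthoacetate
Product: 6 methyl (4E)-4-methylnon-4-en-8-ynoate, via mixed ketene acetal 5 (not isolated)
Conditions: CH3C(OCH3)3 (6 equiv), EtCO2H (0.1 equiv), xylene, 140 °C, MeOH distilled off
Reagents that add atoms: none
Why: Johnson orthoester Claisen rearrangement; the [3,3] shift runs through a chair with the carbinol substituent equatorial and so gives the (E)-trisubstituted alkene (typically >95:5).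

**Step 3**
Reactants: 6 methyl (4E)-4-methylnon-4-en-8-ynoate; 2 isopropenylmagnesium bromide
Product: 9 rac-(6E)-2,6-dimethylundeca-1,6-dien-10-yn-3-ol, via aluminium hemiacetal 7 (not isolated), via aldehyde 8 (not isolated)
Conditions: i-Bu2AlH (1.1 equiv), CH2Cl2, −78 °C; then CH2=C(CH3)MgBr (2.5 equiv, THF), −78 → 0 °C; aq. KNaC4H4O6
Reagents that add atoms: none
Why: One-pot partial ester reduction / Grignard addition; the aluminium hemiacetal is stable at −78 °C and releases the aldehyde only on warming, when the Grignard reagent traps it; the new carbinol centre is racemic and is destroyed in step 4.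

**Step 4**
Reactants: 9 rac-(6E)-2,6-dimethylundeca-1,6-dien-10-yn-3-ol; 4 trimethyl orthoacetate
Product: 11 methyl (4E,8E)-4,8-dimethyltrideca-4,8-dien-12-ynoate, via mixed ketene acetal 10 (not isolated)
Conditions: CH3C(OCH3)3 (6 equiv), EtCO2H (0.1 equiv), xylene, 140 °C, MeOH distilled off
Reagents that add atoms: none
Why: Second Johnson–Claisen rearrangement; the same chair model sets the second (E)-trisubstituted alkene.

**Step 5**
Reactants: 12 propanoyl chloride
Product: 13 (1S,2R,5S)-5-methyl-2-(2-phenylpropan-2-yl)cyclohexyl propanoate [(+)-8-phenylmenthyl propanoate]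
Conditions: (+)-8-phenylmenthol, Et3N, DMAP (cat.), CH2Cl2, 0 °C → rt
Reagents that add atoms: (+)-8-phenylmenthol, O[C@H]1C[C@@H](C)CC[C@@H]1C(C)(C)c1ccccc1
Why: DMAP-catalysed acylation of the secondary alcohol; no stereocentre is touched.

**Step 6**
Reactants: 13 (+)-8-phenylmenthyl propanoate (2.2 equiv); 11 methyl (4E,8E)-4,8-dimethyltrideca-4,8-dien-12-ynoate
Product: 15 (+)-8-phenylmenthyl (2RS,6E,10E)-2,6,10-trimethyl-3-oxopentadeca-6,10-dien-14-ynoate, via lithium enolate 14 (not isolated)
Conditions: LiN(i-Pr)2 (2.3 equiv), THF, −78 °C; then 11, −78 → 0 °C; aq. HCl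
Reagents that add atoms: none
Why: Crossed Claisen condensation; the hindered ester enolate (comparable to a tert-butyl ester enolate) does not self-condense and is acylated by the methyl ester, and the C-2 epimers do not matter because this carbon becomes the radical centre in step 7.

**Step 7**
Reactants: 15 (+)-8-phenylmenthyl (2RS,6E,10E)-2,6,10-trimethyl-3-oxopentadeca-6,10-dien-14-ynoate
Product: 16 (+)-8-phenylmenthyl (4S,5S,9R,10S)-3-oxo-15,16-dinorlabd-8(17)-en-13-yn-19-oate (trans-decalin; ester axial and cis to the C-10 methyl; C-9 chain equatorial)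
Conditions: Mn(OAc)3·2H2O (2.2 equiv), Cu(OAc)2·H2O (1.0 equiv), degassed AcOH, 25 °C; no Lewis acid additive
Reagents that add atoms: none
Why: Oxidative free-radical polyene cyclisation (Snider type): trivalent manganese oxidises the enol to the free C-4 radical, which closes ring A (6-endo, C4–C5) and then ring B (6-endo, C9–C10) through a chair–chair array of the (E,E)-diene (trans fusion, C-9 chain equatorial), the ketone and ester carbonyls lying anti so that the ester ends up axial and cis to the C-10 methyl, the stacked phenyl of the auxiliary shielding one face of the radical so that the (4S,5S,9R,10S) series is favoured (sense assigned from the stacking model; d.r. for such α-methyl esters is modest, roughly 6–9:1 at best, with the minor isomer removed by chromatography), and divalent copper oxidises the tertiary C-8 radical to the exocyclic alkene before it can add to the remote alkyne.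

**Step 8**
Reactants: 16 bicyclic keto ester
Product: 17 (3R,4R,5S,9R,10S)-15,16-dinorlabd-8(17)-en-13-yne-3,19-diol (3-OH equatorial; C-4 CH2OH axial)
Conditions: LiAlH4 (excess), THF, 0 °C → reflux; then H2O, aq. NaOH
Reagents that add atoms: none
Why: Hydride reduction; axial hydride delivery to the C-3 ketone (from the face away from the axial C-4 ester and C-10 methyl) gives the equatorial (3R) alcohol, and the hindered ester is reduced to CH2OH with release of the auxiliary.

**Step 9**
Reactants: 17 alkynyl diol; 18 formaldehyde (as paraformaldehyde)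
Product: 21 (3R,4R,5S,9R,10S,13Z)-13-iodo-16-norlabda-8(17),13-diene-3,15,19-triol, via trilithium propargylic alkoxide 19 (not isolated), via cyclic alkenylaluminate 20 (not isolated)
Conditions: n-BuLi (3.3 equiv), THF, −78 → 0 °C; (CH2O)n, 0 °C → rt; NaAlH2(OCH2CH2OCH3)2 (toluene, excess), 0 °C → rt; I2 (THF), −78 → 0 °C; aq. Na2S2O3
Reagents that add atoms: iodine, II
Why: Telescoped acetylide hydroxymethylation, alkoxide-directed trans-hydroalumination and iodinolysis (Corey/Denmark-type); hydride goes to C-14 and aluminium to C-13 within a five-membered oxa-aluminacycle, and iodine replaces aluminium with retention, so iodine and CH2OH are cis (Z).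

**Step 10**
Reactants: 21 (Z)-iodo allylic alcohol; 22 carbon monoxide
Product: 23 14-deoxyandrographolide [(3R,4R,5S,9R,10S)-3,19-dihydroxylabda-8(17),13-dien-16,15-olide]
Conditions: PdCl2(PPh3)2 (5 mol %), CO (1 atm), Et3N, THF, 50 °C
Reagents that add atoms: none
Why: Palladium-catalysed carbonylative lactonisation (Stille type); oxidative addition to the vinyl iodide with retention, CO insertion, and capture of the acyl-palladium by the cis CH2OH in a five-membered closure that outruns the remote hydroxyls.

**Step 11**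
Reactants: 23 14-deoxyandrographolide
Product: 24 (3R,4R,5S,7S,9S,10S)-3,7,19-trihydroxylabda-8(17),13-dien-16,15-olide (target; 7-OH axial)
Conditions: SeO2 (0.5 equiv), t-BuOOH (2 equiv), CH2Cl2/1,4-dioxane, 0 °C → rt
Reagents that add atoms: tert-butyl hydroperoxide, CC(C)(C)OO (oxygen relayed through SeO2, O=[Se]=O)
Why: SeO2 allylic hydroxylation (ene reaction, then [2,3]-sigmatropic shift) of the 1,1-disubstituted alkene at its ring CH2; oxygen is delivered axially to C-7 on the face opposite the C-10 methyl, as in 8(17)-labdenes and drimenes, and the electron-poor butenolide alkene does not react.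

**Compound list**
1 | pent-4-ynal | C#CCCC=O | starting material
2 | isopropenylmagnesium bromide | CC(=C)[Mg]Br | starting material
3 | rac-2-methylhept-1-en-6-yn-3-ol | C=C(C)C(O)CCC#C | intermediate
4 | trimethyl orthoacetate | CC(OC)(OC)OC | starting material
5 | 3-[(1-methoxyethenyl)oxy]-2-methylhept-1-en-6-yne (mixed ketene acetal) | C=C(OC)OC(CCC#C)C(C)=C | intermediate
6 | methyl (4E)-4-methylnon-4-en-8-ynoate | COC(=O)CC/C(C)=C/CCC#C | intermediate
7 | diisobutylaluminium hemiacetal of 6 | COC(O[Al](CC(C)C)CC(C)C)CC/C(C)=C/CCC#C | intermediate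
8 | (4E)-4-methylnon-4-en-8-ynal | O=CCC/C(C)=C/CCC#C | intermediate
9 | rac-(6E)-2,6-dimethylundeca-1,6-dien-10-yn-3-ol | C=C(C)C(O)CC/C(C)=C/CCC#C | intermediate
10 | (6E)-3-[(1-methoxyethenyl)oxy]-2,6-dimethylundeca-1,6-dien-10-yne (mixed ketene acetal) | C=C(OC)OC(CC/C(C)=C/CCC#C)C(C)=C | intermediate
11 | methyl (4E,8E)-4,8-dimethyltrideca-4,8-dien-12-ynoate | COC(=O)CC/C(C)=C/CC/C(C)=C/CCC#C | intermediate
12 | propanoyl chloride | CCC(=O)Cl | starting material
13 | (1S,2R,5S)-5-methyl-2-(2-phenylpropan-2-yl)cyclohexyl propanoate | CCC(=O)O[C@H]1C[C@@H](C)CC[C@@H]1C(C)(C)c1ccccc1 | intermediate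
14 | lithium enolate of 13 (methyl trans to OLi) | C/C=C(/O[Li])O[C@H]1C[C@@H](C)CC[C@@H]1C(C)(C)c1ccccc1 | intermediate
15 | (1S,2R,5S)-5-methyl-2-(2-phenylpropan-2-yl)cyclohexyl (2RS,6E,10E)-2,6,10-trimethyl-3-oxopentadeca-6,10-dien-14-ynoate | CC(C(=O)CC/C(C)=C/CC/C(C)=C/CCC#C)C(=O)O[C@H]1C[C@@H](C)CC[C@@H]1C(C)(C)c1ccccc1 | intermediate
16 | (1S,2R,5S)-5-methyl-2-(2-phenylpropan-2-yl)cyclohexyl (4S,5S,9R,10S)-3-oxo-15,16-dinorlabd-8(17)-en-13-yn-19-oate | C=C1[C@@H](CCC#C)[C@]2(C)CCC(=O)[C@@](C)(C(=O)O[C@H]3C[C@@H](C)CC[C@@H]3C(C)(C)c3ccccc3)[C@H]2CC1 | intermediate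
17 | (3R,4R,5S,9R,10S)-15,16-dinorlabd-8(17)-en-13-yne-3,19-diol | C=C1[C@@H](CCC#C)[C@]2(C)CC[C@@H](O)[C@@](C)(CO)[C@H]2CC1 | intermediate
18 | formaldehyde (used as paraformaldehyde) | C=O | starting material
19 | trilithium salt of (3R,4R,5S,9R,10S)-16-norlabd-8(17)-en-13-yne-3,15,19-triol | C=C1[C@@H](CCC#CCO[Li])[C@]2(C)CC[C@@H](O[Li])[C@@](C)(CO[Li])[C@H]2CC1 | intermediate
20 | sodium cyclic alkenyl(alkoxy)aluminate (C13–Al–O15 oxa-aluminacycle; 3,19-dilithium alkoxide) | [Na+].C=C1[C@@H](CCC2=CCO[AlH-]2OCCOC)[C@]2(C)CC[C@@H](O[Li])[C@@](C)(CO[Li])[C@H]2CC1 | intermediate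
21 | (3R,4R,5S,9R,10S,13Z)-13-iodo-16-norlabda-8(17),13-diene-3,15,19-triol | C=C1[C@@H](CC/C(I)=C/CO)[C@]2(C)CC[C@@H](O)[C@@](C)(CO)[C@H]2CC1 | intermediate
22 | carbon monoxide | [C-]#[O+] | starting material
23 | 14-deoxyandrographolide | C=C1[C@@H](CCC2=CCOC2=O)[C@]2(C)CC[C@@H](O)[C@@](C)(CO)[C@H]2CC1 | intermediate
24 | (3R,4R,5S,7S,9S,10S)-3,7,19-trihydroxylabda-8(17),13-dien-16,15-olide | C=C1[C@@H](CCC2=CCOC2=O)[C@]2(C)CC[C@@H](O)[C@@](C)(CO)[C@H]2C[C@@H]1O | target

**Step count**
Total: 11 steps. Longest linear sequence: 10 steps (1, 2, 3, 4, 6, 7, 8, 9, 10, 11); step 5 is a one-step side branch.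

**Three steps most likely to fail**

Step 7 (key bicyclisation). The risks are only moderate auxiliary control under the non-chelating conditions that the axial ester requires, competing 5-exo capture of the C-8 radical by the alkyne, and endocyclic alkene isomers.

Step 9 (one-pot trianion hydroxymethylation / hydroalumination / iodination). The fallback sets out from 17 and comes back at 23 without passing 21. Branched-selective alkoxycarbonylation of the terminal alkyne (Pd(OAc)2, 2-(diphenylphosphino)pyridine, CH3SO3H, CO, allyl alcohol as co-solvent) gives prop-2-en-1-yl 2-methylidene-4-[(1R,4aS,5R,6R,8aS)-6-hydroxy-5-(hydroxymethyl)-5,8a-dimethyl-2-methylidenedecahydronaphthalen-1-yl]butanoate F1. Ring-closing metathesis with the second-generation Grubbs catalyst (toluene, 60 °C) then closes the butenolide to 23; the hindered exocyclic alkene stays out of the metathesis.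

Step 11 (allylic hydroxylation: over-oxidation, or the wrong C-7 epimer). The fallback sets out from 23 and comes back at 24 by oxidation then reagent-controlled reduction. Exhaustive SeO2/t-BuOOH oxidation followed by MnO2 (selective for the allylic alcohol) converges all C-7 material to (3R,4R,5S,9S,10R)-3,19-dihydroxy-7-oxolabda-8(17),13-dien-16,15-olide F2. 1,2-Reduction with the (R)-Corey–Bakshi–Shibata oxazaborolidine and catecholborane at −78 °C then gives the (7S) axial alcohol 24 without touching the lactone.

**Further compounds**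
F1 | step 9 | prop-2-en-1-yl 2-methylidene-4-[(1R,4aS,5R,6R,8aS)-6-hydroxy-5-(hydroxymethyl)-5,8a-dimethyl-2-methylidenedecahydronaphthalen-1-yl]butanoate | C=C1[C@@H](CCC(=C)C(=O)OCC=C)[C@]2(C)CC[C@@H](O)[C@@](C)(CO)[C@H]2CC1
F2 | step 11 | (3R,4R,5S,9S,10R)-3,19-dihydroxy-7-oxolabda-8(17),13-dien-16,15-olide | C=C1[C@@H](CCC2=CCOC2=O)[C@]2(C)CC[C@@H](O)[C@@](C)(CO)[C@H]2CC1=O
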